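**Retrosynthetic overview**
1. The 16,17-diacetate (lobane numbering) comes from the trans-16,17-epoxide of the dienyl carbinol fuscol: acetate opens the allylic C16–O bond with inversion, then O17 is acetylated. The epoxide comes from a hydroxyl-directed, catalyst-controlled epoxidation of fuscol (the key C–O step, proposed as new).
2. Fuscol comes from methyl ketone 11 by a vinylogous Horner–Wadsworth–Emmons olefination and double MeLi addition.
3. Ketone 11 comes from (S)-carvone: isopropenyl to acetyl to dioxolane; anti conjugate isopropenylation; anti α-vinylation (quaternary carbon); carbonyl removal; ketal cleavage with epimerisation to the all-equatorial ketone.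
4. Rings: the cyclohexane is carried through from carvone and no carbocycle is built. A dioxolane (made in step 2, removed in step 6) and an oxirane (made in step 9, opened in step 10) are the only rings formed.

Assumption: side-chain atoms are numbered as in lobanes (C13 on the ring, C16/C17 the acetoxy carbons, C18 the carbinol), and the (R,R)-ligand of step 9 is assumed to deliver oxygen to the face that gives 14 (if a model dienol shows the opposite sense, its antipode is used).

**Route**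

Step 1
Reactants: 1 (S)-carvone
Product: 2 (5S)-5-acetyl-2-methylcyclohex-2-en-1-one
Conditions: O3 (1.0 equiv), pyridine, CH2Cl2, −78 °C
Reagents that add atoms: ozone [O-][O+]=O
Why: Ozonolysis (pyridine-mediated, giving the carbonyl directly) cleaves the electron-rich 1,1-disubstituted isopropenyl alkene much faster than the electron-poor enone C=C, and the C5 stereocentre is untouched.

Step 2
Reactants: 2 (5S)-5-acetyl-2-methylcyclohex-2-en-1-one
Product: 3 (5S)-2-methyl-5-(2-methyl-1,3-dioxolan-2-yl)cyclohex-2-en-1-one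
Conditions: HOCH2CH2OH (1.1 equiv), p-TsOH (cat.), benzene, reflux, Dean–Stark
Reagents that add atoms: ethylene glycol OCCO
Why: Acid-catalysed ketalisation is chemoselective because the saturated methyl ketone forms the dioxolane much faster than the conjugated, α-substituted enone carbonyl.

Step 3
Reactants: 3 (5S)-2-methyl-5-(2-methyl-1,3-dioxolan-2-yl)cyclohex-2-en-1-one
Product: 4 trimethyl{[(3R,5S)-2-methyl-5-(2-methyl-1,3-dioxolan-2-yl)-3-(prop-1-en-2-yl)cyclohex-1-en-1-yl]oxy}silane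
Conditions: CH2=C(CH3)MgBr, CuBr·SMe2 (10 mol %), Me3SiCl, HMPA, THF, −78 °C; Et3N
Reagents that add atoms: isopropenylmagnesium bromide C=C(C)[Mg]Br; chlorotrimethylsilane C[Si](C)(C)Cl
Why: Copper-catalysed conjugate addition of the Grignard reagent with silyl trapping: the alkenyl group enters axially, anti to the dioxolanyl group at C5, which sets C3 (3,5-trans), and the regiodefined enolate is captured as the silyl enol ether.

Step 4
Reactants: 4 trimethyl{[(3R,5S)-2-methyl-5-(2-methyl-1,3-dioxolan-2-yl)-3-(prop-1-en-2-yl)cyclohex-1-en-1-yl]oxy}silane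
Product: 7 (2R,3R,5S)-2-ethenyl-2-methyl-5-(2-methyl-1,3-dioxolan-2-yl)-3-(prop-1-en-2-yl)cyclohexan-1-one, via lithium enolate 5 (not isolated), via sulfoxide adduct 6 (not isolated)
Conditions: MeLi, THF, 0 → 23 °C; PhS(O)CH=CH2, −78 → 0 °C; H2O; then toluene, NaHCO3, 110 °C
Reagents that add atoms: phenyl vinyl sulfoxide C=CS(=O)c1ccccc1
Why: The regiospecific lithium enolate adds (Michael addition) to phenyl vinyl sulfoxide as a vinyl cation equivalent on the face anti to the axial C3 isopropenyl group, which sets the quaternary carbon with vinyl trans to isopropenyl, and thermal sulfoxide syn-elimination then unveils the vinyl group.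

Step 5
Reactants: 7 (2R,3R,5S)-2-ethenyl-2-methyl-5-(2-methyl-1,3-dioxolan-2-yl)-3-(prop-1-en-2-yl)cyclohexan-1-one
Product: 9 2-[(1R,3R,4R)-4-ethenyl-4-methyl-3-(prop-1-en-2-yl)cyclohexyl]-2-methyl-1,3-dioxolane, via hydrazone 8 (not isolated)
Conditions: N2H4·H2O, n-BuOH, 115 °C; then KOtBu, DMSO, 25 °C
Reagents that add atoms: none
Why: Wolff–Kishner reduction in its low-temperature variant (preformed hydrazone, KOtBu/DMSO) removes the carbonyl without affecting the ketal or the three alkenes and stays below temperatures at which the 1,5-diene could equilibrate by Cope rearrangement; no stereocentre changes.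

Step 6
Reactants: 9 2-[(1R,3R,4R)-4-ethenyl-4-methyl-3-(prop-1-en-2-yl)cyclohexyl]-2-methyl-1,3-dioxolane
Product: 11 1-[(1S,3R,4R)-4-ethenyl-4-methyl-3-(prop-1-en-2-yl)cyclohexyl]ethan-1-one, via axial-acetyl epimer 10 (not isolated)
Conditions: PPTS, acetone/H2O, 60 °C; then NaOMe, MeOH, 23 °C
Reagents that add atoms: water O
Why: Acetal hydrolysis followed by base-mediated enolisation α to the acetyl group equilibrates the ring carbon to the thermodynamic isomer with vinyl, isopropenyl and acetyl all equatorial (expected about 9:1, minor epimer recycled), which sets cyclohexyl C1 as S.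

Step 7
Reactants: 11 1-[(1S,3R,4R)-4-ethenyl-4-methyl-3-(prop-1-en-2-yl)cyclohexyl]ethan-1-one
Product: 12 ethyl (2E,4E)-5-[(1S,3R,4R)-4-ethenyl-4-methyl-3-(prop-1-en-2-yl)cyclohexyl]hexa-2,4-dienoate
Conditions: (EtO)2P(O)CH2CH=CHCO2Et, LiN(SiMe3)2, THF, −78 → 23 °C
Reagents that add atoms: triethyl 4-phosphonocrotonate CCOC(=O)/C=C/CP(=O)(OCC)OCC
Why: Vinylogous Horner–Wadsworth–Emmons olefination of the methyl ketone gives the (2E,4E)-dienoate as the major isomer (ring substituent trans to the chain), and the minor 4Z isomer is removed by chromatography.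

Step 8
Reactants: 12 ethyl (2E,4E)-5-[(1S,3R,4R)-4-ethenyl-4-methyl-3-(prop-1-en-2-yl)cyclohexyl]hexa-2,4-dienoate
Product: 13 (3E,5E)-6-[(1S,3R,4R)-4-ethenyl-4-methyl-3-(prop-1-en-2-yl)cyclohexyl]-2-methylhepta-3,5-dien-2-ol
Conditions: MeLi (3 equiv), Et2O, −78 → 0 °C; H2O
Reagents that add atoms: methyllithium [Li]C
Why: Double 1,2-addition of the hard organolithium to the ester at low temperature gives the tertiary carbinol (fuscol) without conjugate addition to the dienoate.

Step 9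
Reactants: 13 (3E,5E)-6-[(1S,3R,4R)-4-ethenyl-4-methyl-3-(prop-1-en-2-yl)cyclohexyl]-2-methylhepta-3,5-dien-2-ol
Product: 14 2-[(2S,3R)-3-{(1E)-2-[(1S,3R,4R)-4-ethenyl-4-methyl-3-(prop-1-en-2-yl)cyclohexyl]prop-1-en-1-yl}oxiran-2-yl]propan-2-ol
Conditions: Hf(OtBu)4 (10 mol %), (1R,2R)-N,N′-dihydroxy-N,N′-bis(2,2-diphenylacetyl)cyclohexane-1,2-diamine (12 mol %), PhC(CH3)2OOH (1.5 equiv), 4 Å MS, toluene, 0 °C
Reagents that add atoms: cumene hydroperoxide CC(C)(OO)c1ccccc1
Why: Proposed new method: hydroxyl-directed, catalyst-controlled mono-epoxidation of a tertiary 2,4-dienyl carbinol by a chiral tetravalent hafnium bis(hydroxamate) alkylperoxide, in which the substrate binds hafnium as its alkoxide so that only the allylic C16=C17 bond can reach the metal-bound peroxide oxygen (the C13=C15 bond is held away by the E-diene geometry and the vinyl and isopropenyl groups carry no directing group) and the C2-symmetric ligand pocket, not the remote ring stereocentres, selects the alkene face to set 16R and 17S, the closest known reaction type being the group-4 bis(hydroxamic acid) and titanium tartrate directed epoxidations of simple tertiary allylic alcohols and of primary dienols.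

Step 10
Reactants: 14 2-[(2S,3R)-3-{(1E)-2-[(1S,3R,4R)-4-ethenyl-4-methyl-3-(prop-1-en-2-yl)cyclohexyl]prop-1-en-1-yl}oxiran-2-yl]propan-2-ol
Product: 16 (3S,4S,5E)-6-[(1S,3R,4R)-4-ethenyl-4-methyl-3-(prop-1-en-2-yl)cyclohexyl]-2-hydroxy-2-methylhept-5-ene-3,4-diyl diacetate, via 16-monoacetate 15 (not isolated)
Conditions: Ti(OiPr)4 (1.5 equiv), AcOH (2 equiv), CH2Cl2, 0 → 23 °C; H2O work-up; then Ac2O, pyridine, 23 °C
Reagents that add atoms: acetic acid CC(=O)O; acetic anhydride CC(=O)OC(C)=O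
Why: Titanium-assisted opening of the 2,3-epoxy alcohol by carboxylate at the distal, here allylic, carbon C16 proceeds by SN2 inversion (giving 16S while 17S is retained, the erythro diol pattern), and Ac2O/pyridine then acetylates the secondary 17-OH but not the tertiary 18-OH.

**Compound list**
1 | (S)-carvone, (5S)-2-methyl-5-(prop-1-en-2-yl)cyclohex-2-en-1-one | CC1=CC[C@@H](CC1=O)C(C)=C | starting material
2 | (5S)-5-acetyl-2-methylcyclohex-2-en-1-one | CC1=CC[C@@H](CC1=O)C(C)=O | intermediate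
3 | (5S)-2-methyl-5-(2-methyl-1,3-dioxolan-2-yl)cyclohex-2-en-1-one | CC1=CC[C@@H](CC1=O)C1(C)OCCO1 | intermediate
4 | trimethyl{[(3R,5S)-2-methyl-5-(2-methyl-1,3-dioxolan-2-yl)-3-(prop-1-en-2-yl)cyclohex-1-en-1-yl]oxy}silane | CC1=C(O[Si](C)(C)C)C[C@@H](C2(C)OCCO2)C[C@@H]1C(C)=C | intermediate
5 | lithium enolate: lithium (3R,5S)-2-methyl-5-(2-methyl-1,3-dioxolan-2-yl)-3-(prop-1-en-2-yl)cyclohex-1-en-1-olate | [Li+].CC1=C([O-])C[C@@H](C2(C)OCCO2)C[C@@H]1C(C)=C | intermediate
6 | sulfoxide adduct: (2R,3R,5S)-2-methyl-5-(2-methyl-1,3-dioxolan-2-yl)-2-[2-(phenylsulfinyl)ethyl]-3-(prop-1-en-2-yl)cyclohexan-1-one (mixture at sulfur) | O=S(CC[C@@]1(C)C(=O)C[C@@H](C2(C)OCCO2)C[C@@H]1C(C)=C)c1ccccc1 | intermediate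
7 | (2R,3R,5S)-2-ethenyl-2-methyl-5-(2-methyl-1,3-dioxolan-2-yl)-3-(prop-1-en-2-yl)cyclohexan-1-one | C=C[C@@]1(C)C(=O)C[C@@H](C2(C)OCCO2)C[C@@H]1C(C)=C | intermediate
8 | hydrazone: [(2R,3R,5S)-2-ethenyl-2-methyl-5-(2-methyl-1,3-dioxolan-2-yl)-3-(prop-1-en-2-yl)cyclohexylidene]hydrazine | C=C[C@@]1(C)C(=NN)C[C@@H](C2(C)OCCO2)C[C@@H]1C(C)=C | intermediate
9 | 2-[(1R,3R,4R)-4-ethenyl-4-methyl-3-(prop-1-en-2-yl)cyclohexyl]-2-methyl-1,3-dioxolane | C=C[C@@]1(C)CC[C@@H](C2(C)OCCO2)C[C@@H]1C(C)=C | intermediate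
10 | axial-acetyl epimer: 1-[(1R,3R,4R)-4-ethenyl-4-methyl-3-(prop-1-en-2-yl)cyclohexyl]ethan-1-one | C=C[C@@]1(C)CC[C@@H](C(C)=O)C[C@@H]1C(C)=C | intermediate
11 | 1-[(1S,3R,4R)-4-ethenyl-4-methyl-3-(prop-1-en-2-yl)cyclohexyl]ethan-1-one | C=C[C@@]1(C)CC[C@H](C(C)=O)C[C@@H]1C(C)=C | intermediate
12 | ethyl (2E,4E)-5-[(1S,3R,4R)-4-ethenyl-4-methyl-3-(prop-1-en-2-yl)cyclohexyl]hexa-2,4-dienoate | C=C[C@@]1(C)CC[C@H](/C(C)=C/C=C/C(=O)OCC)C[C@@H]1C(C)=C | intermediate
13 | fuscol, (3E,5E)-6-[(1S,3R,4R)-4-ethenyl-4-methyl-3-(prop-1-en-2-yl)cyclohexyl]-2-methylhepta-3,5-dien-2-ol | C=C[C@@]1(C)CC[C@H](/C(C)=C/C=C/C(C)(C)O)C[C@@H]1C(C)=C | intermediate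
14 | 2-[(2S,3R)-3-{(1E)-2-[(1S,3R,4R)-4-ethenyl-4-methyl-3-(prop-1-en-2-yl)cyclohexyl]prop-1-en-1-yl}oxiran-2-yl]propan-2-ol | C=C[C@@]1(C)CC[C@H](/C(C)=C/[C@H]2O[C@@H]2C(C)(C)O)C[C@@H]1C(C)=C | intermediate
15 | 16-monoacetate: (3S,4S,5E)-6-[(1S,3R,4R)-4-ethenyl-4-methyl-3-(prop-1-en-2-yl)cyclohexyl]-2,3-dihydroxy-2-methylhept-5-en-4-yl acetate | C=C[C@@]1(C)CC[C@H](/C(C)=C/[C@H](OC(C)=O)[C@H](O)C(C)(C)O)C[C@@H]1C(C)=C | intermediate
16 | (3S,4S,5E)-6-[(1S,3R,4R)-4-ethenyl-4-methyl-3-(prop-1-en-2-yl)cyclohexyl]-2-hydroxy-2-methylhept-5-ene-3,4-diyl diacetate | C=C[C@@]1(C)CC[C@H](/C(C)=C/[C@H](OC(C)=O)[C@H](OC(C)=O)C(C)(C)O)C[C@@H]1C(=C)C | target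

**Step count**
Total steps: 10. Longest linear sequence: 10 steps, from (S)-carvone.

**Three steps most likely to fail**

Step 4 (vinylation at a congested quaternary carbon). The Michael addition of a tetrasubstituted enolate to phenyl vinyl sulfoxide may be slow or give proton-transfer by-products. The fallback sets out from 4 and uses electrophilic alkynylation instead: Bu4NF releases the enolate in the presence of 1-[(trimethylsilyl)ethynyl]-1,2-benziodoxol-3(1H)-one (THF, −78 °C), with the same anti approach, to give (2S,3R,5S)-2-ethynyl-2-methyl-5-(2-methyl-1,3-dioxolan-2-yl)-3-(prop-1-en-2-yl)cyclohexan-1-one F1. Semi-hydrogenation over Pd/CaCO3/Pb(OAc)2 with quinoline under H2 then gives 7, where the route is rejoined.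

Step 7 (E/Z control at the new trisubstituted alkene). The vinylogous olefination of a methyl ketone may give too much 4Z isomer. The fallback sets out from 11 and builds the alkene by carbometallation. Kinetic enolisation with LiN(iPr)2 and trapping with ClP(O)(OEt)2 gives diethyl 1-[(1S,3R,4R)-4-ethenyl-4-methyl-3-(prop-1-en-2-yl)cyclohexyl]ethenyl phosphate F2. Elimination with further LiN(iPr)2 gives (1R,2R,4S)-1-ethenyl-4-ethynyl-1-methyl-2-(prop-1-en-2-yl)cyclohexane F3. Zirconium-catalysed syn-methylalumination (AlMe3, Cp2ZrCl2, CH2Cl2) and iodinolysis give (1R,2R,4S)-1-ethenyl-4-[(1E)-1-iodoprop-1-en-2-yl]-1-methyl-2-(prop-1-en-2-yl)cyclohexane F4. A Heck reaction with ethyl acrylate (Pd(OAc)2, Bu4NCl, K2CO3, DMF) then gives 12 with defined 4E geometry, where the route is rejoined.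

Step 9 (the proposed new epoxidation). The dienyl carbinol or the vinyl epoxide may ionise at the Lewis acidic metal, or face control may be poor. The fallback uses known chemistry, sets out from 12 and places the oxirane before the carbinol is made. A nucleophilic, catalyst-controlled conjugate epoxidation of the α,β-bond of the dienoate (Y(OiPr)3, chiral biphenyldiol ligand, Ph3As=O, t-BuOOH, THF, 23 °C) gives ethyl (2S,3R)-3-{(1E)-2-[(1S,3R,4R)-4-ethenyl-4-methyl-3-(prop-1-en-2-yl)cyclohexyl]prop-1-en-1-yl}oxirane-2-carboxylate F5. Double addition of MeMgBr to the ester (THF, −78 °C) then gives 14, where the route is rejoined.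

**Further compounds**
F1 | step 4 | (2S,3R,5S)-2-ethynyl-2-methyl-5-(2-methyl-1,3-dioxolan-2-yl)-3-(prop-1-en-2-yl)cyclohexan-1-one | C#C[C@@]1(C)C(=O)C[C@@H](C2(C)OCCO2)C[C@@H]1C(C)=C
F2 | step 7 | diethyl 1-[(1S,3R,4R)-4-ethenyl-4-methyl-3-(prop-1-en-2-yl)cyclohexyl]ethenyl phosphate | C=C[C@@]1(C)CC[C@H](C(=C)OP(=O)(OCC)OCC)C[C@@H]1C(C)=C
F3 | step 7 | (1R,2R,4S)-1-ethenyl-4-ethynyl-1-methyl-2-(prop-1-en-2-yl)cyclohexane | C=C[C@@]1(C)CC[C@H](C#C)C[C@@H]1C(C)=C
F4 | step 7 | (1R,2R,4S)-1-ethenyl-4-[(1E)-1-iodoprop-1-en-2-yl]-1-methyl-2-(prop-1-en-2-yl)cyclohexane | C=C[C@@]1(C)CC[C@H](/C(C)=C/I)C[C@@H]1C(C)=C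
F5 | step 9 | ethyl (2S,3R)-3-{(1E)-2-[(1S,3R,4R)-4-ethenyl-4-methyl-3-(prop-1-en-2-yl)cyclohexyl]prop-1-en-1-yl}oxirane-2-carboxylate | C=C[C@@]1(C)CC[C@H](/C(C)=C/[C@H]2O[C@@H]2C(=O)OCC)C[C@@H]1C(C)=C
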